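The 1,2-dioxolane ring (O1–O2–C3–C4–C5) is cut into a C5–O1–O2 unit and a C3=C4 alkene. A catalytic asymmetric (3+2) annulation joins the peroxycarbenium ion released from a racemic, acyclic silyl peroxyketal to methyl 3-methylbut-3-enoate. C4–C5 and O2–C3 form in one operation, closing the ring with its O–O bond already in place and setting both fully substituted stereocentres. The step exploits C5 as a masked ketone carbon and the gem-disubstituted C3 as a masked tertiary cation. The acid-sensitive triene is kept away from it: the precursor carries only an (E)-iodoalkene, and Suzuki coupling completes the (7E,9E,12Z) chain afterwards.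

Key step: step 5

Assumption 1: ring numbering is O1, O2, C3 (bears CH2CO2H), C4 (CH2), C5 (bears the C15 chain). The target is (3R,5S), which places the two ring methyl groups trans and the two large arms on opposite faces.
Assumption 2: the sense of induction of the chiral acid cannot be predicted. Its two antipodes are equally accessible, and the one that proves to be matched to (3R,5S) is used.

Step 1
Reactants: 1 4-bromo-2-methylbut-1-ene; 2 6-bromohex-1-yne
Product: 4 2-methyldec-1-en-9-yne, via Grignard reagent 3 (not isolated)
Conditions: Mg, THF, rt (1 to 3, 2.3 equiv); then 2, Li2CuCl4 (3 mol %), NMP, THF, −10 to 0 °C; aq NH4Cl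
Reagents that add atoms: none
Why: Copper-catalysed Kochi cross-coupling of a primary alkyl Grignard reagent with a primary alkyl bromide; the first equivalent of 3 only deprotonates the alkyne of 2, and the resulting magnesium acetylide does not transfer from copper, so the six-methylene tether is assembled without protecting groups.

Step 2
Reactants: 4 2-methyldec-1-en-9-yne
Product: 6 (E)-1-iodo-9-methyldeca-1,9-diene, via alkenylzirconocene chloride 5 (not isolated)
Conditions: Cp2Zr(H)Cl (1.1 equiv), CH2Cl2, rt, dark; then I2 (1.1 equiv), 0 °C
Reagents that add atoms: iodine, II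
Why: Schwartz hydrozirconation adds Zr–H syn across the terminal alkyne, with zirconium at the terminus, far faster than it touches the 1,1-disubstituted alkene, and iodinolysis of the C–Zr bond with retention fixes the (E)-iodoalkene.

Step 3
Reactants: 6 (E)-1-iodo-9-methyldeca-1,9-diene
Product: 8 (E)-9-hydroperoxy-1-iodo-9-methoxydec-1-ene (racemic), via carbonyl oxide 7 (not isolated)
Conditions: O3 (about 1 equiv, Sudan Red 7B as end-point indicator), CH2Cl2/MeOH 3:1, −78 °C; N2 purge; concentration below 20 °C
Reagents that add atoms: ozone, [O-][O+]=O; methanol, CO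
Why: Criegee ozonolysis in a participating solvent: the electron-rich 1,1-dialkylalkene outruns the inductively deactivated iodoalkene, the primary ozonide fragments to formaldehyde and the more substituted carbonyl oxide 7, and methanol traps 7 as the hydroperoxyketal, whose racemic centre does not matter because step 5 erases it.

Step 4
Reactants: 8 (E)-9-hydroperoxy-1-iodo-9-methoxydec-1-ene
Product: 9 triethyl{[(E)-10-iodo-2-methoxydec-9-en-2-yl]peroxy}silane (racemic)
Conditions: Et3SiCl (1.2 equiv), imidazole (2 equiv), DMF, 0 °C
Reagents that add atoms: chlorotriethylsilane, CC[Si](Cl)(CC)CC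
Why: Standard O-silylation of the acidic hydroperoxide under mild base, which blocks self-condensation of the hydroperoxide and installs the silyl group that later serves as the turnover agent.

Step 5
Reactants: 9 triethyl{[(E)-10-iodo-2-methoxydec-9-en-2-yl]peroxy}silane; 10 methyl 3-methylbut-3-enoate (3 equiv)
Product: 13 methyl 2-[(3R,5S)-5-[(E)-8-iodooct-7-en-1-yl]-3,5-dimethyl-1,2-dioxolan-3-yl]acetate, via peroxycarbenium ion 11 (not isolated), via tertiary C3 carbocation 12 (not isolated)
Conditions: IDPi (BINOL-derived imidodiphosphorimidate, 3,3'-aryl groups, N-triflyl core; 5 mol %, with the enantiomer chosen for (3R,5S)-13), PhMe, Ar, −78 to −60 °C; Et3N quench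
Reagents that add atoms: none
Why: Proposed new method: the confined, strongly acidic IDPi (H–X*, and Et3Si–X* once turnover starts) strips the methoxy group from racemic 9, so both enantiomers converge on the planar peroxycarbenium ion 11 held as a contact ion pair with the chiral anion X*; the CH2 terminus of 10 attacks C5 (C4–C5 bond, Markovnikov) to give the tertiary C3 cation 12, which is captured by the silylated distal peroxide oxygen (O2–C3 bond), and the expelled Et3Si+ is passed on to methanol or X*, which closes the catalytic cycle. The closest known reaction type is the SnCl4- or TiCl4-promoted (3+2) annulation of silyl peroxyketals with alkenes, which delivers racemic 1,2-dioxolanes; new is only its operation under asymmetric counteranion-directed catalysis, a mode established for oxocarbenium ions, for methyl-versus-alkyl discrimination at ketone carbons and for C–O closure onto tertiary cations derived from 1,1-disubstituted alkenes. One ring is closed, the 1,2-dioxolane, by a stepwise polar (3+2) process whose last event is a five-membered collapse of the O2 lone pair onto the C3 cation, outside the exo/endo classes because no bond at C3 is broken. C5 is set in the C–C bond formation by the anion pocket, which has to tell CH3 from the CH2-alkyl arm on the enantiotopic faces of 11; C3 is set in the closure, where an envelope transition state places CH2CO2Me anti to the long C5 chain (ring methyl groups trans, as required) and the anion reinforces this intrinsic bias. The step needs attack by the 1,1-disubstituted alkene of 10 and not by the iodoalkene of 9 (secured by the inductive deactivation of C=C–I and the excess of 10), ionisation of C–OMe and not of C–OOSi (the more basic, less hindered oxygen is activated) and closure faster than proton loss from 12 (low temperature, non-basic anion).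

Step 6
Reactants: 14 (Z)-hex-3-en-1-ol
Product: 15 (Z)-hex-3-enal
Conditions: IBX (1.3 equiv), DMSO, rt; pentane extraction; used at once
Reagents that add atoms: none
Why: IBX oxidation of a primary alcohol under neutral conditions stops at the aldehyde and avoids the acid or base that would pull the (Z)-β,γ-alkene into conjugation.

Step 7
Reactants: 15 (Z)-hex-3-enal
Product: 16 2-[(1E,4Z)-hepta-1,4-dien-1-yl]-4,4,5,5-tetramethyl-1,3,2-dioxaborolane
Conditions: Cl2CHBpin (2 equiv), CrCl2 (8 equiv), LiI (4 equiv), THF, rt
Reagents that add atoms: 2-(dichloromethyl)-4,4,5,5-tetramethyl-1,3,2-dioxaborolane, ClC(Cl)B1OC(C)(C)C(C)(C)O1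
Why: Takai–Utimoto olefination: the gem-dichromium boronate reagent adds to the aldehyde and eliminates through the anti arrangement to give the (E)-alkenylboronate, under neutral conditions that leave the skipped (Z)-alkene in place.

Step 8
Reactants: 13 methyl 2-[(3R,5S)-5-[(E)-8-iodooct-7-en-1-yl]-3,5-dimethyl-1,2-dioxolan-3-yl]acetate; 16 2-[(1E,4Z)-hepta-1,4-dien-1-yl]-4,4,5,5-tetramethyl-1,3,2-dioxaborolane
Product: 18 2-[(3R,5S)-3,5-dimethyl-5-[(7E,9E,12Z)-pentadeca-7,9,12-trien-1-yl]-1,2-dioxolan-3-yl]acetic acid, via methyl ester 17 (not isolated)
Conditions: Pd(dppf)Cl2·CH2Cl2 (5 mol %), 1 M aq LiOH (5 equiv), THF, degassed, dark, rt, stirred on until the ester is consumed; then 0.5 M HCl to pH 4, 0 °C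
Reagents that add atoms: lithium hydroxide, [Li+].[OH-]
Why: Suzuki–Miyaura alkenyl–alkenyl coupling proceeds with retention at both partners to give the (E,E)-diene, palladium cross-coupling being tolerated by di-tertiary dialkyl peroxides (no α-hydrogen, so no Kornblum–DeLaMare cleavage), and the same hydroxide then saponifies the unhindered methyl ester faster than it can enolise it, so C3 should not be scrambled by retro-oxa-Michael opening.

Compound list
1 | 4-bromo-2-methylbut-1-ene | C=C(C)CCBr | starting material
2 | 6-bromohex-1-yne | C#CCCCCBr | starting material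
3 | (3-methylbut-3-en-1-yl)magnesium bromide (not isolated) | C=C(C)CC[Mg]Br | intermediate
4 | 2-methyldec-1-en-9-yne | C=C(C)CCCCCCC#C | intermediate
5 | chlorobis(cyclopentadienyl)[(E)-9-methyldeca-1,9-dien-1-yl]zirconium (not isolated, Cp drawn σ-bound) | C=C(C)CCCCCC/C=C/[Zr](Cl)(C1C=CC=C1)C1C=CC=C1 | intermediate
6 | (E)-1-iodo-9-methyldeca-1,9-diene | C=C(C)CCCCCC/C=C/I | intermediate
7 | (E)-10-iododec-9-en-2-one O-oxide, carbonyl oxide (not isolated) | CC(CCCCCC/C=C/I)=[O+][O-] | intermediate
8 | (E)-9-hydroperoxy-1-iodo-9-methoxydec-1-ene (racemic) | COC(C)(CCCCCC/C=C/I)OO | intermediate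
9 | triethyl{[(E)-10-iodo-2-methoxydec-9-en-2-yl]peroxy}silane (racemic) | COC(C)(CCCCCC/C=C/I)OO[Si](CC)(CC)CC | intermediate
10 | methyl 3-methylbut-3-enoate | C=C(C)CC(=O)OC | starting material
11 | peroxycarbenium ion, [(E)-10-iododec-9-en-2-ylidene](triethylsilyloxy)oxonium, ion pair with the catalyst anion (not isolated) | CC(CCCCCC/C=C/I)=[O+]O[Si](CC)(CC)CC | intermediate
12 | tertiary C3 carbocation with C5 already (S)-configured, ion pair with the catalyst anion (not isolated) | I/C=C/CCCCCC[C@@](OO[Si](CC)(CC)CC)(C)C[C+](C)CC(=O)OC | intermediate
13 | methyl 2-[(3R,5S)-5-[(E)-8-iodooct-7-en-1-yl]-3,5-dimethyl-1,2-dioxolan-3-yl]acetate | I/C=C/CCCCCC[C@@]1(C)C[C@](C)(CC(=O)OC)OO1 | intermediate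
14 | (Z)-hex-3-en-1-ol | CC/C=C\CCO | starting material
15 | (Z)-hex-3-enal | CC/C=C\CC=O | intermediate
16 | 2-[(1E,4Z)-hepta-1,4-dien-1-yl]-4,4,5,5-tetramethyl-1,3,2-dioxaborolane | CC/C=C\C/C=C/B1OC(C)(C)C(C)(C)O1 | intermediate
17 | methyl 2-[(3R,5S)-3,5-dimethyl-5-[(7E,9E,12Z)-pentadeca-7,9,12-trien-1-yl]-1,2-dioxolan-3-yl]acetate (not isolated) | CC/C=C\C/C=C/C=C/CCCCCC[C@@]1(C)C[C@](C)(CC(=O)OC)OO1 | intermediate
18 | 2-[(3R,5S)-3,5-dimethyl-5-[(7E,9E,12Z)-pentadeca-7,9,12-trien-1-yl]-1,2-dioxolan-3-yl]acetic acid | CC/C=C\C/C=C/C=C/CCCCCC[C@@]1(C)C[C@](C)(CC(=O)O)OO1 | target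

Total step count: 8. Longest linear sequence: 6 (steps 1, 2, 3, 4, 5, 8).

Steps most likely to fail

Step 5 (Proposed new method).
- **Risk:** the anion pocket may discriminate poorly between the two faces of the peroxycarbenium carbon, because methyl and n-alkyl differ little. Closure at C3 may show low trans/cis selectivity. The C3 cation may lose a proton instead of closing. The acid may move the alkene of 10 into conjugation before it reacts.
- **Fallback (known chemistry):** it sets out from 9 and 10. The established stoichiometric Lewis-acid annulation (SnCl4, 1 equiv, CH2Cl2, −78 to −40 °C) forms the same two bonds and should give the racemic dioxolane ester F1 as a trans/cis mixture. The trans pair is separated on silica gel and resolved by preparative chromatography on a polysaccharide chiral stationary phase, with the iodine atom available for assignment by anomalous dispersion on a crystalline derivative. The route is rejoined at 13.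

Step 3.
- **Risk:** the iodoalkene or the iodine atom may be over-oxidised once the reactive alkene is consumed. Part of the primary ozonide may fragment in the unwanted direction.
- **Fallback:** it sets out from 6 and avoids ozone, so the O–O bond comes from O2 instead.
  - Lemieux–Johnson cleavage (OsO4 cat., NaIO4, 2,6-lutidine, dioxane/H2O) takes the electron-rich 1,1-disubstituted alkene and spares the iodoalkene, and should give (E)-10-iododec-9-en-2-one F2.
  - Et3SiOTf/Et3N in CH2Cl2 gives the triethylsilyl enol ether F3. It is drawn as the terminal regioisomer, and the internal isomers formed with it converge on the same product.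
  - Cobalt-catalysed Mukaiyama–Isayama peroxidation (Co(thd)2, O2, Et3SiH, DCE) gives the silyl monoperoxyketal F4.
  - Under the conditions of step 5, F4 loses its silyloxy group instead of a methoxy group, passes through the same ion 11 and rejoins the route at 13.

Step 8.
- **Risk:** low-valent palladium or free phosphine may reductively cleave the O–O bond. The dienylboronate may protodeboronate. Hydroxide may trigger retro-oxa-Michael opening at the ester stage, with loss of configuration at C3. The doubly allylic CH2 may autoxidise.
- **Fallback:** it sets out from 13 and 15 and removes the base altogether.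
  - Hodgson-type chromium(II) olefination of 15 with Bu3SnCHBr2 (CrCl2, LiI, THF/DMF) should give tributyl[(1E,4Z)-hepta-1,4-dien-1-yl]stannane F5.
  - A base-free Stille coupling of F5 with 13 (Pd2(dba)3, AsPh3, NMP, rt) gives 17, which is now isolated.
  - The ester is cleaved at pH 7 with a lipase or esterase in phosphate buffer/acetone, and the route is rejoined at 18.

Further compounds
F1 | step 5 | methyl 2-[5-[(E)-8-iodooct-7-en-1-yl]-3,5-dimethyl-1,2-dioxolan-3-yl]acetate (racemic, trans/cis mixture) | COC(=O)CC1(C)CC(C)(CCCCCC/C=C/I)OO1
F2 | step 3 | (E)-10-iododec-9-en-2-one | CC(=O)CCCCCC/C=C/I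
F3 | step 3 | triethyl{[(E)-10-iododeca-1,9-dien-2-yl]oxy}silane | C=C(CCCCCC/C=C/I)O[Si](CC)(CC)CC
F4 | step 3 | triethyl{[(E)-10-iodo-2-(triethylsilyloxy)dec-9-en-2-yl]peroxy}silane (racemic) | CC(CCCCCC/C=C/I)(O[Si](CC)(CC)CC)OO[Si](CC)(CC)CC
F5 | step 8 | tributyl[(1E,4Z)-hepta-1,4-dien-1-yl]stannane | CC/C=C\C/C=C/[Sn](CCCC)(CCCC)CCCC
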